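**Retrosynthetic overview**
- The depside C(=O)–O bond between the ring A carboxyl and the C4 oxygen of ring B is cut first, giving a ring A acid and benzyl 4-hydroxy-2-methoxy-6-pentylbenzoate, which is made from olivetol.
- The route rests on one feature of ring A: C6, which carries the CH2 of the 2-oxoheptyl chain, is ortho to the carboxyl-bearing C1, and it is the only open ortho position because C2 carries oxygen. The C6–CH2 bond is therefore cut back to the C6–H bond of 2-(benzyloxy)-4-methoxybenzoic acid and a hexanoyl sulfoxonium ylide.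
- Both benzene rings are bought. The only ring closed is the isocoumarin lactone in step 3; hydroxide opens it again in step 4.
- The ketone is masked as a dioxolane for the esterification; hydrogenolysis of the benzyl ether and benzyl ester ends the route.

Key step: step 3

Remark on the chemistry: the target has no stereocenter, so no step controls configuration; keto acid 8 appears first as a transient intermediate of step 3 and then as the isolated product of step 4, and keeps one number.

**Route**

Step 1
Reactants: 1 2-hydroxy-4-methoxybenzoic acid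
Product: 3 2-(benzyloxy)-4-methoxybenzoic acid, via benzyl 2-(benzyloxy)-4-methoxybenzoate 2 (not isolated)
Conditions: BnBr, K2CO3, DMF, 60 °C; then NaOH, MeOH/H2O, 70 °C; aq. HCl
Reagents that add atoms: benzyl bromide BrCc1ccccc1; sodium hydroxide [Na+].[OH-]
Why: Williamson benzylation of phenoxide and carboxylate followed in the same flask by saponification should leave the aryl benzyl ether untouched, because hydroxide cleaves only the benzyl ester.

Step 2
Reactants: 4 trimethylsulfoxonium iodide; 5 hexanoyl chloride
Product: 7 1-[dimethyl(oxo)-lambda6-sulfanylidene]heptan-2-one, via dimethylsulfoxonium methylide 6 (not isolated)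
Conditions: KOtBu (3 equiv), 4 (3 equiv), THF, reflux; then 5 (1 equiv), 0 °C to rt
Reagents that add atoms: none
Why: C-acylation of dimethylsulfoxonium methylide (the Corey-Chaykovsky reagent) by the acid chloride, with a second equivalent of methylide taking up HCl, is the standard entry to carbonyl-stabilised sulfoxonium ylides.

Step 3
Reactants: 3 2-(benzyloxy)-4-methoxybenzoic acid; 7 1-[dimethyl(oxo)-lambda6-sulfanylidene]heptan-2-one
Product: 9 8-(benzyloxy)-6-methoxy-3-pentyl-1H-isochromen-1-one, via 2-(benzyloxy)-4-methoxy-6-(2-oxoheptyl)benzoic acid 8 (not isolated)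
Conditions: [Cp*RhCl2]2 (2.5 mol %), AgSbF6 (10 mol %), NaOAc (1 equiv), CF3CH2OH, 80 °C
Reagents that add atoms: none
Why: Acetate-assisted concerted metalation-deprotonation by the cationic Cp*Rh species (trivalent rhodium), directed by the carboxylate of 3, gives a five-membered rhodacycle at C6; ylide 7 binds through carbon, dimethyl sulfoxide leaves to give a rhodium carbene, and migratory insertion into the aryl-rhodium bond followed by protodemetalation releases keto acid 8. The carboxyl oxygen of 8 then adds to the ketone in a 6-exo-trig closure and loss of water gives the enol lactone (the pyranone ring of 9, a temporary ring that step 4 opens). The closest known reaction type is the carboxylate-directed C-H acylmethylation and annulation of benzoic acids with sulfoxonium ylides to 3-substituted isocoumarins under Cp*Rh catalysis. No stereocenter is formed. The step needs site selectivity only, and the substrate secures it: the carboxylate reaches only C2 and C6, C2 carries the benzyloxy group, and C3 and C5 lie outside the reach of the five-membered metallacycle. Sodium acetate keeps the acid as its carboxylate, which should suppress protonation of the ylide and the O-alkylation that would follow.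

Step 4
Reactants: 9 8-(benzyloxy)-6-methoxy-3-pentyl-1H-isochromen-1-one
Product: 8 2-(benzyloxy)-4-methoxy-6-(2-oxoheptyl)benzoic acid
Conditions: KOH, EtOH/H2O, 70 °C; then cold 1 M HCl to pH 3, 0 °C
Reagents that add atoms: potassium hydroxide [K+].[OH-]
Why: Saponification of the enol lactone is irreversible in base because the expelled enolate tautomerises to the ketone, and acidification in the cold should deliver the open keto acid before it can relactonise.

Step 5
Reactants: 8 2-(benzyloxy)-4-methoxy-6-(2-oxoheptyl)benzoic acid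
Product: 10 prop-2-en-1-yl 2-(benzyloxy)-4-methoxy-6-(2-oxoheptyl)benzoate
Conditions: allyl bromide, KHCO3, DMF, rt
Reagents that add atoms: allyl bromide C=CCBr
Why: SN2 O-alkylation of the carboxylate under bicarbonate, which is too weak a base to enolise the benzylic ketone, gives an ester that can later be removed at the allyl carbon without attack on the hindered carbonyl.

Step 6
Reactants: 10 prop-2-en-1-yl 2-(benzyloxy)-4-methoxy-6-(2-oxoheptyl)benzoate
Product: 11 prop-2-en-1-yl 2-(benzyloxy)-4-methoxy-6-[(2-pentyl-1,3-dioxolan-2-yl)methyl]benzoate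
Conditions: TMSOCH2CH2OTMS, TMSOTf (cat.), CH2Cl2, −78 to −20 °C; pyridine quench
Reagents that add atoms: 1,2-bis(trimethylsilyloxy)ethane C[Si](C)(C)OCCO[Si](C)(C)C
Why: Noyori ketalisation with the bis-silyl glycol and catalytic TMSOTf runs under aprotic conditions at low temperature, where the di-ortho-substituted ester should not lactonise onto the activated ketone.

Step 7
Reactants: 11 prop-2-en-1-yl 2-(benzyloxy)-4-methoxy-6-[(2-pentyl-1,3-dioxolan-2-yl)methyl]benzoate
Product: 12 2-(benzyloxy)-4-methoxy-6-[(2-pentyl-1,3-dioxolan-2-yl)methyl]benzoic acid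
Conditions: Pd(PPh3)4 (3 mol %), morpholine, THF, rt; NaH2PO4 buffer (pH 5) work-up, used at once
Reagents that add atoms: none
Why: Tsuji-Trost deallylation, in which zerovalent palladium ionises the allyl ester to a pi-allyl complex that morpholine captures, runs under basic conditions that leave the dioxolane and the benzyl ether intact.

Step 8
Reactants: 13 olivetol (5-pentylbenzene-1,3-diol)
Product: 14 2,4-dihydroxy-6-pentylbenzoic acid
Conditions: MeOMgOCO2Me (2 M in DMF), 120 °C; then cold aq. HCl
Reagents that add atoms: methoxymagnesium methyl carbonate COC(=O)O[Mg]OC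
Why: Kolbe-Schmitt-type carboxylation with the Stiles reagent, in which magnesium chelation delivers CO2 ortho to a phenoxide, is the known way from 5-alkylresorcinols to 2,4-dihydroxy-6-alkylbenzoic acids.

Step 9
Reactants: 14 2,4-dihydroxy-6-pentylbenzoic acid
Product: 15 benzyl 2,4-dihydroxy-6-pentylbenzoate
Conditions: BnBr (1.05 equiv), KHCO3, DMF, rt
Reagents that add atoms: benzyl bromide BrCc1ccccc1
Why: SN2 alkylation of the carboxylate under bicarbonate should spare both phenols, which are not deprotonated, and room temperature avoids decarboxylation of the resorcylic acid.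

Step 10
Reactants: 15 benzyl 2,4-dihydroxy-6-pentylbenzoate
Product: 16 benzyl 2-hydroxy-6-pentyl-4-(prop-2-en-1-yloxy)benzoate
Conditions: allyl bromide (1.05 equiv), K2CO3, acetone, reflux
Reagents that add atoms: allyl bromide C=CCBr
Why: Williamson allylation should go to the C4 hydroxyl because the C2 hydroxyl is held in a hydrogen bond to the ester carbonyl and is less acidic.

Step 11
Reactants: 16 benzyl 2-hydroxy-6-pentyl-4-(prop-2-en-1-yloxy)benzoate
Product: 17 benzyl 2-methoxy-6-pentyl-4-(prop-2-en-1-yloxy)benzoate
Conditions: MeI, K2CO3, DMF, 50 °C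
Reagents that add atoms: iodomethane CI
Why: Williamson methylation of the remaining chelated phenol under more forcing conditions should proceed with the benzyl ester and the allyl ether inert to carbonate.

Step 12
Reactants: 17 benzyl 2-methoxy-6-pentyl-4-(prop-2-en-1-yloxy)benzoate
Product: 18 benzyl 4-hydroxy-2-methoxy-6-pentylbenzoate
Conditions: Pd(PPh3)4 (3 mol %), morpholine, THF, rt
Reagents that add atoms: none
Why: Tsuji-Trost cleavage of the aryl allyl ether, with phenoxide as leaving group and morpholine as allyl acceptor, is orthogonal to the benzyl ester, which zerovalent palladium does not ionise under these conditions.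

Step 13
Reactants: 12 2-(benzyloxy)-4-methoxy-6-[(2-pentyl-1,3-dioxolan-2-yl)methyl]benzoic acid; 18 benzyl 4-hydroxy-2-methoxy-6-pentylbenzoate
Product: 19 benzyl 4-({2-(benzyloxy)-4-methoxy-6-[(2-pentyl-1,3-dioxolan-2-yl)methyl]benzoyl}oxy)-2-methoxy-6-pentylbenzoate
Conditions: DCC, DMAP (cat.), CH2Cl2, 0 °C to rt
Reagents that add atoms: none
Why: Steglich esterification, in which DMAP relays the O-acylisourea as an acylpyridinium ion to the unhindered C4 phenol of ring B, runs under neutral conditions that keep the dioxolane.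

Step 14
Reactants: 19 benzyl 4-({2-(benzyloxy)-4-methoxy-6-[(2-pentyl-1,3-dioxolan-2-yl)methyl]benzoyl}oxy)-2-methoxy-6-pentylbenzoate
Product: 20 benzyl 4-{[2-(benzyloxy)-4-methoxy-6-(2-oxoheptyl)benzoyl]oxy}-2-methoxy-6-pentylbenzoate
Conditions: PPTS, acetone/H2O, 50 °C
Reagents that add atoms: water O
Why: Acid-catalysed hydrolysis of the dialkyl dioxolane under buffered conditions should be far faster than cleavage of the hindered aryl ester or of the benzyl groups.

Step 15
Reactants: 20 benzyl 4-{[2-(benzyloxy)-4-methoxy-6-(2-oxoheptyl)benzoyl]oxy}-2-methoxy-6-pentylbenzoate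
Product: 21 confluentic acid
Conditions: H2 (1 atm), 10% Pd/C, EtOAc, rt
Reagents that add atoms: none
Why: Hydrogenolysis over palladium on carbon should cleave the benzyl ether and the benzyl ester in one operation, while the aliphatic ketone and the aryl ester are inert.

**Compound list**
1 | 2-hydroxy-4-methoxybenzoic acid | COc1ccc(C(=O)O)c(O)c1 | starting material
2 | benzyl 2-(benzyloxy)-4-methoxybenzoate | COc1ccc(C(=O)OCc2ccccc2)c(OCc2ccccc2)c1 | intermediate
3 | 2-(benzyloxy)-4-methoxybenzoic acid | COc1ccc(C(=O)O)c(OCc2ccccc2)c1 | intermediate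
4 | trimethylsulfoxonium iodide | C[S+](C)(C)=O.[I-] | starting material
5 | hexanoyl chloride | CCCCCC(=O)Cl | starting material
6 | dimethylsulfoxonium methylide | [CH2-][S+](C)(C)=O | intermediate
7 | 1-[dimethyl(oxo)-lambda6-sulfanylidene]heptan-2-one | CCCCCC(=O)C=S(C)(C)=O | intermediate
8 | 2-(benzyloxy)-4-methoxy-6-(2-oxoheptyl)benzoic acid | CCCCCC(=O)Cc1cc(OC)cc(OCc2ccccc2)c1C(=O)O | intermediate
9 | 8-(benzyloxy)-6-methoxy-3-pentyl-1H-isochromen-1-one | CCCCCC1=Cc2cc(OC)cc(OCc3ccccc3)c2C(=O)O1 | intermediate
10 | prop-2-en-1-yl 2-(benzyloxy)-4-methoxy-6-(2-oxoheptyl)benzoate | CCCCCC(=O)Cc1cc(OC)cc(OCc2ccccc2)c1C(=O)OCC=C | intermediate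
11 | prop-2-en-1-yl 2-(benzyloxy)-4-methoxy-6-[(2-pentyl-1,3-dioxolan-2-yl)methyl]benzoate | CCCCCC1(Cc2cc(OC)cc(OCc3ccccc3)c2C(=O)OCC=C)OCCO1 | intermediate
12 | 2-(benzyloxy)-4-methoxy-6-[(2-pentyl-1,3-dioxolan-2-yl)methyl]benzoic acid | CCCCCC1(Cc2cc(OC)cc(OCc3ccccc3)c2C(=O)O)OCCO1 | intermediate
13 | olivetol | CCCCCc1cc(O)cc(O)c1 | starting material
14 | 2,4-dihydroxy-6-pentylbenzoic acid | CCCCCc1cc(O)cc(O)c1C(=O)O | intermediate
15 | benzyl 2,4-dihydroxy-6-pentylbenzoate | CCCCCc1cc(O)cc(O)c1C(=O)OCc1ccccc1 | intermediate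
16 | benzyl 2-hydroxy-6-pentyl-4-(prop-2-en-1-yloxy)benzoate | CCCCCc1cc(OCC=C)cc(O)c1C(=O)OCc1ccccc1 | intermediate
17 | benzyl 2-methoxy-6-pentyl-4-(prop-2-en-1-yloxy)benzoate | CCCCCc1cc(OCC=C)cc(OC)c1C(=O)OCc1ccccc1 | intermediate
18 | benzyl 4-hydroxy-2-methoxy-6-pentylbenzoate | CCCCCc1cc(O)cc(OC)c1C(=O)OCc1ccccc1 | intermediate
19 | benzyl 4-({2-(benzyloxy)-4-methoxy-6-[(2-pentyl-1,3-dioxolan-2-yl)methyl]benzoyl}oxy)-2-methoxy-6-pentylbenzoate | CCCCCc1cc(OC(=O)c2c(CC3(CCCCC)OCCO3)cc(OC)cc2OCc2ccccc2)cc(OC)c1C(=O)OCc1ccccc1 | intermediate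
20 | benzyl 4-{[2-(benzyloxy)-4-methoxy-6-(2-oxoheptyl)benzoyl]oxy}-2-methoxy-6-pentylbenzoate | CCCCCC(=O)Cc1cc(OC)cc(OCc2ccccc2)c1C(=O)Oc1cc(CCCCC)c(C(=O)OCc2ccccc2)c(OC)c1 | intermediate
21 | confluentic acid | CCCCCC(=O)Cc1cc(OC)cc(O)c1C(=O)Oc1cc(CCCCC)c(C(=O)O)c(OC)c1 | target

**Step count**
Total: 15 steps. Longest linear sequence: 9 steps (steps 1, 3, 4, 5, 6, 7, 13, 14, 15).

**Steps most likely to fail**

Step 3. The free acid may protonate the ylide carbon, after which the carboxylate displaces dimethyl sulfoxide and the acid is consumed by O-alkylation. Metalation at C6 may also be slow next to a carboxylate twisted by the benzyloxy group, so that the electron-rich acid loses CO2 first. The fallback replaces C-H functionalization by lateral lithiation and acylation; it sets out from hexanoyl chloride 5 and comes back at isocoumarin 9. Compound 5 is converted with N,O-dimethylhydroxylamine hydrochloride and pyridine into N-methoxy-N-methylhexanamide F1. Purchased methyl 2-hydroxy-4-methoxy-6-methylbenzoate F2 is benzylated (BnBr, K2CO3, DMF) to methyl 2-(benzyloxy)-4-methoxy-6-methylbenzoate F3. Deprotonation of the C6 methyl group with LiN(iPr)2 in THF at −78 °C gives [3-(benzyloxy)-5-methoxy-2-(methoxycarbonyl)benzyl]lithium F4, and acylation with F1 gives methyl 2-(benzyloxy)-4-methoxy-6-(2-oxoheptyl)benzoate F5. Heating with catalytic p-TsOH in toluene with removal of methanol should close the enol lactone to 9.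

Step 13. Acyl transfer to the phenol may be slow at the di-ortho-substituted carbonyl, so that the O-acylisourea rearranges to the N-acylurea, or the acid-labile dioxolane is lost on the activated acid and the lactone re-forms. The fallback uses an isolated acyl fluoride and a phenoxide; it sets out from acid 12 and comes back at depside 19. Cyanuric fluoride and pyridine in CH2Cl2 convert 12 into 2-(benzyloxy)-4-methoxy-6-[(2-pentyl-1,3-dioxolan-2-yl)methyl]benzoyl fluoride F6. This small, neutral acyl donor is then treated with the cesium phenoxide of 18 (Cs2CO3, MeCN) to give 19.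

Step 6. The silylated ketone may be captured by the neighbouring ester carbonyl oxygen, or may enolise toward the benzylic CH2, before the second C-O bond of the ketal forms, so that ketal closure stalls. The fallback changes the mask to a dithioacetal, which is released by S-alkylation and not by acid; it sets out from keto ester 10 and comes back at keto depside 20, so acid step 14 also falls away. Ethane-1,2-dithiol and BF3·OEt2 in CH2Cl2 at 0 °C convert 10 into prop-2-en-1-yl 2-(benzyloxy)-4-methoxy-6-[(2-pentyl-1,3-dithiolan-2-yl)methyl]benzoate F7. Deallylation as in step 7 gives 2-(benzyloxy)-4-methoxy-6-[(2-pentyl-1,3-dithiolan-2-yl)methyl]benzoic acid F8. Coupling with 18 (DCC, DMAP) gives benzyl 4-({2-(benzyloxy)-4-methoxy-6-[(2-pentyl-1,3-dithiolan-2-yl)methyl]benzoyl}oxy)-2-methoxy-6-pentylbenzoate F9. MeI and CaCO3 in aqueous MeCN then release the ketone at neutral pH to give 20; all sulfur is removed before the palladium step.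

**Further compounds**
F1 | step 3 | N-methoxy-N-methylhexanamide | CCCCCC(=O)N(C)OC
F2 | step 3 | methyl 2-hydroxy-4-methoxy-6-methylbenzoate (purchased) | COc1cc(C)c(C(=O)OC)c(O)c1
F3 | step 3 | methyl 2-(benzyloxy)-4-methoxy-6-methylbenzoate | COc1cc(C)c(C(=O)OC)c(OCc2ccccc2)c1
F4 | step 3 | [3-(benzyloxy)-5-methoxy-2-(methoxycarbonyl)benzyl]lithium | [Li]Cc1cc(OC)cc(OCc2ccccc2)c1C(=O)OC
F5 | step 3 | methyl 2-(benzyloxy)-4-methoxy-6-(2-oxoheptyl)benzoate | CCCCCC(=O)Cc1cc(OC)cc(OCc2ccccc2)c1C(=O)OC
F6 | step 13 | 2-(benzyloxy)-4-methoxy-6-[(2-pentyl-1,3-dioxolan-2-yl)methyl]benzoyl fluoride | CCCCCC1(Cc2cc(OC)cc(OCc3ccccc3)c2C(F)=O)OCCO1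
F7 | step 6 | prop-2-en-1-yl 2-(benzyloxy)-4-methoxy-6-[(2-pentyl-1,3-dithiolan-2-yl)methyl]benzoate | CCCCCC1(Cc2cc(OC)cc(OCc3ccccc3)c2C(=O)OCC=C)SCCS1
F8 | step 6 | 2-(benzyloxy)-4-methoxy-6-[(2-pentyl-1,3-dithiolan-2-yl)methyl]benzoic acid | CCCCCC1(Cc2cc(OC)cc(OCc3ccccc3)c2C(=O)O)SCCS1
F9 | step 6 | benzyl 4-({2-(benzyloxy)-4-methoxy-6-[(2-pentyl-1,3-dithiolan-2-yl)methyl]benzoyl}oxy)-2-methoxy-6-pentylbenzoate | CCCCCc1cc(OC(=O)c2c(CC3(CCCCC)SCCS3)cc(OC)cc2OCc2ccccc2)cc(OC)c1C(=O)OCc1ccccc1
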